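**Retrosynthetic overview**
- The bicyclo[3.1.0]hexene (cyclopentene and cyclopropane together) is closed last by cycloisomerisation of an acyclic 1,5-enyne; one stereocentre plus the (E)-alkene geometry relay the other three centres.
- The enyne comes from a preformed α-methoxy-γ-pyrone (first ring made) and an α-chiral aldehyde by Horner–Wadsworth–Emmons olefination.
- Key disconnection: the bond between the aldehyde α-carbon and the α-carbon of the ethyl ketone (a 1,4-dicarbonyl). The aldehyde α-carbon is made electrophilic as a chiral enamine radical cation (enolonium equivalent) and is trapped by the central carbon of 3-methoxypenta-1,2-diene, an α-acylvinyl anion equivalent.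
- Building blocks: crotonaldehyde and 1-propynyllithium; methoxyallene and iodoethane; methyl 2-methyl-3-oxopentanoate and N-methoxy-N-methylpropanamide.
- Ring order: pyrone, then both carbocycles in the final step.

Assumption: the propargylic methine of the hexynal fragment is carried as a 1:1 epimer mixture because it becomes sp2 in the last step; 1-propynyllithium and methoxyallene are taken as catalogue chemicals.

**Route**

Step 1
Reactants: 1 (E)-but-2-enal (crotonaldehyde); 2 1-propynyllithium
Product: 4 3-methylhex-4-ynal (racemic), via aluminate enolate 3 (not isolated)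
Conditions: Al(OC6H3Ph2-2,6)3 (1.1 equiv, from AlMe3 + 3 equiv 2,6-diphenylphenol), toluene, −78 °C; then 2 (1.5 equiv), THF, −78 °C; 1 M HCl
Reagents that add atoms: none
Why: Conjugate alkynylation of an enal: the bulky aluminium tris(aryloxide) buries the carbonyl so the lithium alkynide adds 1,4; the new C3 centre is racemic and is erased in step 8.

Step 2
Reactants: 5 1-methoxypropa-1,2-diene (methoxyallene); 6 iodoethane
Product: 8 3-methoxypenta-1,2-diene, via 1-lithio-1-methoxyallene 7 (not isolated)
Conditions: n-BuLi (1.05 equiv), THF, −40 °C; then 6, −40 °C to rt; distil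
Reagents that add atoms: none
Why: α-Lithiation of the alkoxyallene at the oxygen-bearing carbon followed by SN2 alkylation with a primary iodide (standard alkoxyallene chemistry).

Step 3 (key step)
Reactants: 4 3-methylhex-4-ynal; 8 3-methoxypenta-1,2-diene (2.5 equiv)
Product: 10 (2R)-3-methyl-2-(3-oxopent-1-en-2-yl)hex-4-ynal (C3 epimers), via O-methyl oxocarbenium nitrate 9 (not isolated)
Conditions: (2S,5S)-5-benzyl-2-tert-butyl-3-methylimidazolidin-4-one·CF3CO2H (20 mol %), (NH4)2Ce(NO3)6 (2.2 equiv), 2,6-di-tert-butylpyridine (2 equiv), H2O (2 equiv), acetone, −20 °C, 24 h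
Reagents that add atoms: water, O
Why: Proposed new method: organo-SOMO activation, in which tetravalent cerium oxidises the chiral enamine of 4 to a 3π-electron radical cation whose α-carbon is electrophilic, the enol-ether π bond of allene 8 traps it at the central carbon, a second cerium equivalent oxidises the resulting α-methoxyallyl radical to oxocarbenium 9 and water releases the α-methylene ketone, so two normally nucleophilic α-carbons are joined as a 1,4-dicarbonyl; the benzyl group of the (2S,5S) catalyst shields one enamine face and sets the 2R centre; the closest known reactions are the enantioselective SOMO α-enolation of aldehydes with enolsilanes and the use of silyloxyallenes as α-acylvinyl anion equivalents.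

Step 4
Reactants: 11 methyl 2-methyl-3-oxopentanoate; 12 N-methoxy-N-methylpropanamide
Product: 14 methyl 2,4-dimethyl-3,5-dioxoheptanoate, via sodium lithium dianion 13 (not isolated)
Conditions: NaH (1.1 equiv), THF, 0 °C; n-BuLi (1.05 equiv), 0 °C; then 12, 0 °C to rt; aq HCl
Reagents that add atoms: none
Why: Weiler β-keto ester dianion acylation: the γ-carbanion attacks the Weinreb amide, whose stable tetrahedral adduct prevents over-addition; the two methine centres are enolisable and irrelevant.

Step 5
Reactants: 14 methyl 2,4-dimethyl-3,5-dioxoheptanoate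
Product: 15 6-ethyl-4-hydroxy-3,5-dimethyl-2H-pyran-2-one
Conditions: DBU (1.2 equiv), toluene, 80 °C; aq HCl
Reagents that add atoms: none
Why: Base-mediated lactonisation of the β,δ-diketo ester (δ-enolate oxygen onto the ester, loss of methanol) gives the 4-hydroxy-2-pyranone.

Step 6
Reactants: 15 6-ethyl-4-hydroxy-3,5-dimethyl-2H-pyran-2-one
Product: 17 2-ethyl-6-methoxy-3,5-dimethyl-4H-pyran-4-one, via hydroxypyrylium triflate 16 (not isolated)
Conditions: MeOTf (1.2 equiv), CH2Cl2, rt; aq NaHCO3
Reagents that add atoms: methyl trifluoromethanesulfonate, COS(=O)(=O)C(F)(F)F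
Why: The hard methylating agent alkylates the lactone carbonyl oxygen to give 2-methoxy-4-hydroxypyrylium 16, and loss of the OH proton on work-up leaves the α-methoxy-γ-pyrone (regioselective O-methylation of a 4-hydroxy-2-pyranone).

Step 7
Reactants: 17 2-ethyl-6-methoxy-3,5-dimethyl-4H-pyran-4-one (1.05 equiv); 10 (2R)-3-methyl-2-(3-oxopent-1-en-2-yl)hex-4-ynal (0.9 equiv)
Product: 21 2-methoxy-3,5-dimethyl-6-[(2E,4R)-5-methyl-4-(3-oxopent-1-en-2-yl)oct-2-en-6-yn-2-yl]-4H-pyran-4-one (C5 epimers), via lithium dienolate 18 (not isolated), via pyronylethylphosphonate 19 (not isolated), via lithiated phosphonate 20 (not isolated)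
Conditions: LiN(SiMe3)2 (2.0 equiv), THF, −78 °C; ClP(O)(OEt)2 (1.0 equiv), −78 to −40 °C; then 10, −78 to 0 °C; aq NH4Cl
Reagents that add atoms: none
Why: Lateral lithiation of the 2-ethyl group gives vinylogous enolate 18, C-phosphorylation restores the pyrone, and the second equivalent of amide converts 19 directly into carbanion 20 so that no free strong base remains when aldehyde 10 is added; Horner–Wadsworth–Emmons olefination of the α-branched aldehyde with this α-methyl stabilised phosphonate gives the (E)-trisubstituted alkene and leaves the 4R centre untouched at low temperature.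

Step 8
Reactants: 21 2-methoxy-3,5-dimethyl-6-[(2E,4R)-5-methyl-4-(3-oxopent-1-en-2-yl)oct-2-en-6-yn-2-yl]-4H-pyran-4-one
Product: 22 2-methoxy-3,5-dimethyl-6-[(1S,4R,5R,6S)-1,3,6-trimethyl-4-(3-oxopent-1-en-2-yl)bicyclo[3.1.0]hex-2-en-6-yl]-4H-pyran-4-one (target)
Conditions: Ph3PAuCl (5 mol %), AgSbF6 (5 mol %), CH2Cl2, 0 °C to rt
Reagents that add atoms: none
Why: Monovalent-gold 1,5-enyne cycloisomerisation: the trisubstituted alkene attacks the Ph3PAu+-activated alkyne 5-endo to give a cyclopropyl carbene, and a 1,2-hydride shift from the propargylic CH(CH3) forms the ring alkene and converges both epimers; the (E)-geometry is transferred stereospecifically (methyl endo, pyrone exo) and A(1,3) strain at the 4R centre puts the side chain anti to the new cyclopropane, which fixes the 1S, 5R and 6S centres.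

**Compound list**

1 | (E)-but-2-enal (crotonaldehyde) | C/C=C/C=O | starting material
2 | 1-propynyllithium | [Li]C#CC | starting material
3 | lithium [(3-methylhex-1-en-4-yn-1-yl)oxy]tris(2,6-diphenylphenoxy)aluminate | CC#CC(C)C=CO[Al-](Oc1c(-c2ccccc2)cccc1-c1ccccc1)(Oc1c(-c2ccccc2)cccc1-c1ccccc1)Oc1c(-c2ccccc2)cccc1-c1ccccc1.[Li+] | intermediate
4 | 3-methylhex-4-ynal (racemic) | CC#CC(C)CC=O | intermediate
5 | 1-methoxypropa-1,2-diene (methoxyallene) | C=C=COC | starting material
6 | iodoethane | CCI | starting material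
7 | 1-lithio-1-methoxypropa-1,2-diene | C=C=C([Li])OC | intermediate
8 | 3-methoxypenta-1,2-diene | C=C=C(CC)OC | intermediate
9 | (2R)-3-methyl-2-[3-(methyloxoniumylidene)pent-1-en-2-yl]hex-4-ynal nitrate (O-methyl oxocarbenium ion of 10, C3 epimers) | C=C(C(CC)=[O+]C)[C@@H](C(C)C#CC)C=O.[O-][N+](=O)[O-] | intermediate
10 | (2R)-3-methyl-2-(3-oxopent-1-en-2-yl)hex-4-ynal (C3 epimers) | C=C(C(=O)CC)[C@@H](C(C)C#CC)C=O | intermediate
11 | methyl 2-methyl-3-oxopentanoate | CCC(=O)C(C)C(=O)OC | starting material
12 | N-methoxy-N-methylpropanamide | CCC(=O)N(C)OC | starting material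
13 | sodium lithium 1-methoxy-2-methylpenta-1,3-diene-1,3-diolate (dianion of 11) | CC=C([O-])C(C)=C([O-])OC.[Na+].[Li+] | intermediate
14 | methyl 2,4-dimethyl-3,5-dioxoheptanoate (stereoisomer and tautomer mixture) | CCC(=O)C(C)C(=O)C(C)C(=O)OC | intermediate
15 | 6-ethyl-4-hydroxy-3,5-dimethyl-2H-pyran-2-one | CCc1oc(=O)c(C)c(O)c1C | intermediate
16 | 6-ethyl-4-hydroxy-2-methoxy-3,5-dimethylpyrylium trifluoromethanesulfonate | CCc1[o+]c(OC)c(C)c(O)c1C.[O-]S(=O)(=O)C(F)(F)F | intermediate
17 | 2-ethyl-6-methoxy-3,5-dimethyl-4H-pyran-4-one | CCc1oc(OC)c(C)c(=O)c1C | intermediate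
18 | lithium 2-ethylidene-6-methoxy-3,5-dimethyl-2H-pyran-4-olate | CC=C1OC(OC)=C(C)C(O[Li])=C1C | intermediate
19 | diethyl [1-(6-methoxy-3,5-dimethyl-4-oxo-4H-pyran-2-yl)ethyl]phosphonate | CCOP(=O)(OCC)C(C)c1oc(OC)c(C)c(=O)c1C | intermediate
20 | lithium salt of 19 (phosphonate carbanion drawn as the 2-ylidene-pyran-4-olate) | CCOP(=O)(OCC)C(C)=C1OC(OC)=C(C)C(O[Li])=C1C | intermediate
21 | 2-methoxy-3,5-dimethyl-6-[(2E,4R)-5-methyl-4-(3-oxopent-1-en-2-yl)oct-2-en-6-yn-2-yl]-4H-pyran-4-one (C5 epimers) | C=C(C(=O)CC)[C@@H](C(C)C#CC)/C=C(\C)c1oc(OC)c(C)c(=O)c1C | intermediate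
22 | 2-methoxy-3,5-dimethyl-6-[(1S,4R,5R,6S)-1,3,6-trimethyl-4-(3-oxopent-1-en-2-yl)bicyclo[3.1.0]hex-2-en-6-yl]-4H-pyran-4-one | C=C(C(=O)CC)[C@H]1C(C)=C[C@@]2(C)[C@@H]1[C@]2(C)c1oc(OC)c(C)c(=O)c1C | target

**Totals**

Total step count: 8. Longest linear sequence: 5 steps (steps 4, 5, 6, 7, 8, from methyl 2-methyl-3-oxopentanoate).

**Three steps most likely to fail**

Step 3 (key coupling). An alkyl allenyl ether has not been used to trap an enamine radical cation. It may hydrolyse or be oxidised by the cerium salt before it reacts, or the oxocarbenium ion may be intercepted at the CH2 terminus. The product is also a β,γ-unsaturated α-chiral aldehyde that can racemise or slip into conjugation, so it is used at once. Fallback, setting out from 4 and returning at 10: the polarity reversal is moved to the ketone partner. Commercial diethyl (2-oxobutyl)phosphonate is brominated (NaH, then NBS, THF, 0 °C) to diethyl (1-bromo-2-oxobutyl)phosphonate F1. Aldehyde 4 is alkylated with F1 under merged enamine and photoredox catalysis ((2R,5S)-2-tert-butyl-3,5-dimethylimidazolidin-4-one triflate 20 mol %, Ru(bpy)3Cl2 0.5 mol %, 2,6-lutidine, DMF, visible light). The 5S centre of this catalyst should shield the same enamine face as in step 3 (predicted from the enamine model used there), and the electrophilic phosphonyl-stabilised α-keto radical gives (2S)-2-[1-(diethoxyphosphoryl)-2-oxobutyl]-3-methylhex-4-ynal F2; the descriptor changes only because phosphorus raises the priority of the new substituent. A Horner–Wadsworth–Emmons methylenation of F2 with aqueous formaldehyde and K2CO3 (THF, 0 °C) then gives 10.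

Step 7 (one-pot phosphorylation and olefination). Three things can go wrong: the dienolate 18 may be phosphorylated on oxygen, the carbanion 20 may add in Michael fashion to the α-methylene ketone of 10, or it may enolise the acidic α-centre of 10. Fallback, setting out from 17 and returning at 21: a neutral Wittig reaction replaces the lithium carbanion. Radical bromination of 17 (NBS, AIBN, PhCF3, 80 °C) gives 2-(1-bromoethyl)-6-methoxy-3,5-dimethyl-4H-pyran-4-one F3. Triphenylphosphine (MeCN, 80 °C) converts it into [1-(6-methoxy-3,5-dimethyl-4-oxo-4H-pyran-2-yl)ethyl]triphenylphosphonium bromide F4. Aqueous NaOH in CH2Cl2 gives the pyrone-stabilised ylide 2-methoxy-3,5-dimethyl-6-[1-(triphenylphosphoranylidene)ethyl]-4H-pyran-4-one F5, which condenses with 10 in toluene at 60 °C, without added base, to give the (E)-alkene 21.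

Step 8 (cycloisomerisation). The pyrone-conjugated alkene is a weaker nucleophile than the alkenes usually used, the α-methylene ketone is a second (electron-poor) 1,5-enyne partner, and its carbonyl oxygen can attack the activated alkyne. A more electrophilic phosphite-gold catalyst is the first adjustment. Fallback, setting out from 21 and returning at 22: the enone is masked for the ring closure. Thiophenol with catalytic triethylamine (CH2Cl2, 0 °C) adds to the methylene ketone to give the phenylsulfanylmethyl ketone F6 (the C(=CH2) unit of 21 replaced by CH(CH2SPh), epimer mixture). The same Ph3PAuCl/AgSbF6 cycloisomerisation at 10 mol % gives the bicyclic sulfide F7. NaIO4 (MeOH/H2O, 0 °C) gives the sulfoxide F8, and its syn-elimination in toluene at 80 °C restores the α-methylene ketone of 22. This fallback removes the enone interference; it does not help if the pyronyl alkene itself is too unreactive.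

**Further compounds**

F1 | step 3 | diethyl (1-bromo-2-oxobutyl)phosphonate | CCC(=O)C(Br)P(=O)(OCC)OCC
F2 | step 3 | (2S)-2-[1-(diethoxyphosphoryl)-2-oxobutyl]-3-methylhex-4-ynal (epimers at C3 and at the phosphonate carbon) | CCC(=O)C(P(=O)(OCC)OCC)[C@@H](C(C)C#CC)C=O
F3 | step 7 | 2-(1-bromoethyl)-6-methoxy-3,5-dimethyl-4H-pyran-4-one | CC(Br)c1oc(OC)c(C)c(=O)c1C
F4 | step 7 | [1-(6-methoxy-3,5-dimethyl-4-oxo-4H-pyran-2-yl)ethyl]triphenylphosphonium bromide | CC(c1oc(OC)c(C)c(=O)c1C)[P+](c1ccccc1)(c1ccccc1)c1ccccc1.[Br-]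
F5 | step 7 | 2-methoxy-3,5-dimethyl-6-[1-(triphenylphosphoranylidene)ethyl]-4H-pyran-4-one | CC(=P(c1ccccc1)(c1ccccc1)c1ccccc1)c1oc(OC)c(C)c(=O)c1C
F6 | step 8 | 2-methoxy-3,5-dimethyl-6-[(2E,4R)-5-methyl-4-(3-oxo-1-(phenylsulfanyl)pentan-2-yl)oct-2-en-6-yn-2-yl]-4H-pyran-4-one (epimer mixture) | CCC(=O)C(CSc1ccccc1)[C@@H](C(C)C#CC)/C=C(\C)c1oc(OC)c(C)c(=O)c1C
F7 | step 8 | 2-methoxy-3,5-dimethyl-6-[(1S,4S,5R,6S)-1,3,6-trimethyl-4-(3-oxo-1-(phenylsulfanyl)pentan-2-yl)bicyclo[3.1.0]hex-2-en-6-yl]-4H-pyran-4-one | CCC(=O)C(CSc1ccccc1)[C@H]1C(C)=C[C@@]2(C)[C@@H]1[C@]2(C)c1oc(OC)c(C)c(=O)c1C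
F8 | step 8 | 2-methoxy-3,5-dimethyl-6-[(1S,4S,5R,6S)-1,3,6-trimethyl-4-(3-oxo-1-(phenylsulfinyl)pentan-2-yl)bicyclo[3.1.0]hex-2-en-6-yl]-4H-pyran-4-one | CCC(=O)C(CS(=O)c1ccccc1)[C@H]1C(C)=C[C@@]2(C)[C@@H]1[C@]2(C)c1oc(OC)c(C)c(=O)c1C
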